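**Plan**

- Retrosynthesis: after removal of three benzyl and two silyl ethers, ring C is cut at O1–C8a and C4–C4a. This takes the C8a/C4a pair of ring A out of an acyl–oxygen bond and leaves 3,5-bis(benzyloxy)benzyne and a 4-aryl β-lactone (O1, C2, C3, C4) that carries ring B and the whole side chain.
- Enabling feature: ring C holds the aldol array O1–C2–C3–C4(=O), a latent β-lactone, whose two ends sit on adjacent carbons of ring A. The C5 oxygen next to C4a polarises the aryne so that O1 bonds to C8a and the acyl carbon C4 to C4a.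
- Further cuts: the lactone C–O bond (β-hydroxy acid); the C1'–C2 bond together with C3 and C4 (carbonylative malonate coupling at an aryl bromide); the C7''–aryl bond (Weinreb amide plus Grignard reagent); the C8''–O4' bond (Mitsunobu ether).
- Forward order: glycerate, aryl ether, aryl ketone, erythro alcohol (side chain on ring B), β-keto ester, β-hydroxy acid, four-membered lactone, two-atom ring expansion that forms ring C and joins ring A, deprotection.
- Stereochemistry: C8'' from methyl (R)-glycerate, inverted in the Mitsunobu step; C7'' by chelation-controlled hydride addition relayed from C8''; C2 by catalyst-controlled transfer hydrogenation, carried with retention through lactonisation and ring expansion.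

Key step: step 13

Remark: the SMILES is read as the (2S)-flavanone carrying an erythro (7''R,8''S) guaiacylglycerol unit on O4'; flavanone numbering is used for rings A, B and C, and C7''–C9'' for the side chain.

Abbreviation: Ar* = 4-{[(1R,2S)-1-[4-(benzyloxy)-3-methoxyphenyl]-1-(tert-butyldimethylsilyloxy)-3-(triisopropylsilyloxy)propan-2-yl]oxy}-3,5-dimethoxyphenyl.

**Route**

Step 1
Reactants: 1 methyl (R)-2,2-dimethyl-1,3-dioxolane-4-carboxylate
Product: 2 methyl (R)-2,3-dihydroxypropanoate
Conditions: Amberlyst 15, MeOH–H2O (9:1), 23 °C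
Reagents that add atoms: none
Why: Acid-catalysed acetal hydrolysis frees the diol without touching the stereocenter or the methyl ester.

Step 2
Reactants: 2 methyl (R)-2,3-dihydroxypropanoate
Product: 3 methyl (R)-2-hydroxy-3-(triisopropylsilyloxy)propanoate
Conditions: TIPSCl, imidazole, CH2Cl2, 0 °C
Reagents that add atoms: triisopropylsilyl chloride, CC(C)[Si](Cl)(C(C)C)C(C)C
Why: The primary hydroxyl is silylated selectively for steric reasons, and the bulky, non-coordinating TIPS ether later keeps O9'' out of any metal chelate.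

Step 3
Reactants: 3 methyl (R)-2-hydroxy-3-(triisopropylsilyloxy)propanoate; 4 4-bromo-2,6-dimethoxyphenol
Product: 5 methyl (S)-2-(4-bromo-2,6-dimethoxyphenoxy)-3-(triisopropylsilyloxy)propanoate
Conditions: PPh3, DIAD, toluene, 0 to 23 °C
Reagents that add atoms: none
Why: Mitsunobu etherification of an α-hydroxy ester by the phenol is an SN2 displacement with inversion, so the (R)-carbinol should become the (S)-aryl ether that is C8'' of the target.

Step 4
Reactants: 5 methyl (S)-2-(4-bromo-2,6-dimethoxyphenoxy)-3-(triisopropylsilyloxy)propanoate; 6 1-(benzyloxy)-4-bromo-2-methoxybenzene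
Product: 9 (S)-1-[4-(benzyloxy)-3-methoxyphenyl]-2-(4-bromo-2,6-dimethoxyphenoxy)-3-(triisopropylsilyloxy)propan-1-one, via Weinreb amide 7 (not isolated), via aryl Grignard reagent 8 (not isolated)
Conditions: MeNHOMe·HCl, i-PrMgCl, THF, −20 °C; then 8 (from 6, Mg, THF), −20 to 0 °C; aq NH4Cl
Reagents that add atoms: none
Why: Weinreb ketone synthesis in one pot: the magnesium chelate of the tetrahedral adduct stops the addition at the ketone, the aryl bromide is inert to the Grignard reagent, and the low temperature should protect the α-stereocenter.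

Step 5
Reactants: 9 (S)-1-[4-(benzyloxy)-3-methoxyphenyl]-2-(4-bromo-2,6-dimethoxyphenoxy)-3-(triisopropylsilyloxy)propan-1-one
Product: 10 (1R,2S)-1-[4-(benzyloxy)-3-methoxyphenyl]-2-(4-bromo-2,6-dimethoxyphenoxy)-3-(triisopropylsilyloxy)propan-1-ol
Conditions: Zn(BH4)2, Et2O, −30 °C; aq NH4Cl
Reagents that add atoms: none
Why: Chelation-controlled reduction (Cram chelate model): zinc bridges the carbonyl oxygen and the α-aryloxy oxygen, hydride enters from the face of the α-hydrogen, and the erythro (1R,2S) alcohol should predominate.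

Step 6
Reactants: 10 (1R,2S)-1-[4-(benzyloxy)-3-methoxyphenyl]-2-(4-bromo-2,6-dimethoxyphenoxy)-3-(triisopropylsilyloxy)propan-1-ol
Product: 11 (1R,2S)-1-[4-(benzyloxy)-3-methoxyphenyl]-2-(4-bromo-2,6-dimethoxyphenoxy)-1-(tert-butyldimethylsilyloxy)-3-(triisopropylsilyloxy)propane (Ar*–Br)
Conditions: TBSOTf, 2,6-lutidine, CH2Cl2, 0 °C
Reagents that add atoms: tert-butyldimethylsilyl trifluoromethanesulfonate, CC(C)(C)[Si](C)(C)OS(=O)(=O)C(F)(F)F
Why: Silyl triflate silylation of the hindered benzylic alcohol masks the last free hydroxyl against the later acylating and aryne conditions.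

Step 7
Reactants: 11 Ar*–Br
Product: 12 ethyl 3-oxo-3-Ar*-propanoate
Conditions: CO (1 atm), KO2CCH2CO2Et, Pd(dba)2 (5 mol %), Xantphos, MgCl2, Et3N, THF, 80 °C; aq citric acid
Reagents that add atoms: carbon monoxide, [C-]#[O+]; potassium ethyl malonate, CCOC(=O)CC(=O)[O-].[K+]
Why: Palladium-catalysed carbonylative coupling of the aryl bromide with the magnesium enolate of the malonate half ester, followed by decarboxylation, should install the β-keto ester at the only C–Br bond in one operation.

Step 8
Reactants: 12 ethyl 3-oxo-3-Ar*-propanoate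
Product: 13 ethyl (S)-3-hydroxy-3-Ar*-propanoate
Conditions: RuCl[(S,S)-TsDPEN](p-cymene) (1 mol %), HCO2H–Et3N (5:2), DMF, 40 °C
Reagents that add atoms: none
Why: Noyori–Ikariya asymmetric transfer hydrogenation: the (S,S)-catalyst differentiates aryl from CH2CO2Et as it does aryl from methyl in acetophenone and should give the (S)-carbinol under catalyst control, the remote side-chain centers having no influence.

Step 9
Reactants: 13 ethyl (S)-3-hydroxy-3-Ar*-propanoate
Product: 14 (S)-3-hydroxy-3-Ar*-propanoic acid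
Conditions: LiOH, THF–H2O, 0 °C; then aq HCl to pH 4, 0 °C
Reagents that add atoms: lithium hydroxide, [Li+].[OH-]
Why: Mild saponification of the ethyl ester should leave the silyl ethers and the β-hydroxy stereocenter intact.

Step 10
Reactants: 14 (S)-3-hydroxy-3-Ar*-propanoic acid
Product: 15 (S)-4-Ar*-oxetan-2-one
Conditions: PhSO2Cl, pyridine, 0 °C
Reagents that add atoms: none
Why: Carboxyl activation as the mixed sulfonic anhydride and 4-exo-trig attack of the hydroxyl give the β-lactone with retention at the carbinol carbon, the two meta methoxy groups and the twisted 4-alkoxy group keeping the benzylic C–O bond from ionising.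

Step 11
Reactants: 16 3,5-bis(benzyloxy)phenol
Product: 17 3,5-bis(benzyloxy)-2-bromophenol
Conditions: NBS, i-Pr2NH (cat.), CH2Cl2, 0 °C
Reagents that add atoms: N-bromosuccinimide, O=C1CCC(=O)N1Br
Why: Amine-catalysed NBS bromination of phenols is ortho-selective, and the two ortho positions of 16 are equivalent.

Step 12
Reactants: 17 3,5-bis(benzyloxy)-2-bromophenol
Product: 20 3,5-bis(benzyloxy)-2-(trimethylsilyl)phenyl trifluoromethanesulfonate, via aryl trimethylsilyl ether 18 (not isolated), via lithium ortho-silylphenolate 19 (not isolated)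
Conditions: HMDS, THF, 70 °C, evaporate; n-BuLi, THF, −100 °C; Tf2O, −100 to 0 °C
Reagents that add atoms: hexamethyldisilazane, C[Si](C)(C)N[Si](C)(C)C; trifluoromethanesulfonic anhydride, O=S(=O)(OS(=O)(=O)C(F)(F)F)C(F)(F)F
Why: O-silylation, bromine–lithium exchange and retro-Brook 1,3-shift of silicon from oxygen to carbon give the ortho-silyl phenolate, which is trapped as the triflate (the standard route to ortho-silylaryl triflates).

Step 13
Reactants: 15 (S)-4-Ar*-oxetan-2-one; 20 3,5-bis(benzyloxy)-2-(trimethylsilyl)phenyl trifluoromethanesulfonate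
Product: 22 (S)-5,7-bis(benzyloxy)-2-Ar*-chroman-4-one, via 3,5-bis(benzyloxy)benzyne 21 (not isolated)
Conditions: CsF, MeCN–THF (4:1), 23 °C, slow addition of 20 (2 equiv)
Reagents that add atoms: none
Why: Proposed new method: fluoride-induced 1,2-elimination of 20 gives aryne 21; the ring oxygen O1 of the strained lactone, whose lone pair is only weakly delocalised into the carbonyl, adds to the aryne carbon remote from the C5 benzyloxy group, the aryl anion formed at C4a attacks the activated acyl carbon C4, and the resulting benzoxete-fused bicycle collapses by cleavage of the O1–C4 bond with release of four-ring strain. The closest known reaction type is the σ-insertion of arynes into the N–C(=O) bond of cyclic ureas and β-lactams and into the C–C bond of cyclic β-keto esters, which likewise enlarges the ring by two atoms. Ring C is closed by intermolecular O1–C8a bond formation followed by 4-exo-trig attack of C4a on C4 and fragmentation, a net four- to six-membered ring expansion that makes both bonds to ring A. No stereocenter is created: C2 is carried over with retention because its bond to O1 is never broken, and C7'' and C8'' are remote and untouched. The step needs regioselectivity (O1 to C8a, acyl to C4a), secured by the polarisation of the 3-alkoxyaryne, and chemoselectivity for the lactone oxygen over the aryl and hindered silyl ethers, secured by a high concentration of 15, slow release of the aryne and room temperature, at which TIPS and secondary TBS ethers should survive CsF.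

Step 14
Reactants: 22 (S)-5,7-bis(benzyloxy)-2-Ar*-chroman-4-one
Product: 23 (S)-5,7-bis(benzyloxy)-2-[4-{[(1R,2S)-1-[4-(benzyloxy)-3-methoxyphenyl]-1,3-dihydroxypropan-2-yl]oxy}-3,5-dimethoxyphenyl]chroman-4-one
Conditions: HF·pyridine, pyridine, THF, 0 to 23 °C
Reagents that add atoms: none
Why: Buffered HF·pyridine should cleave both silyl ethers under mildly acidic conditions that avoid base-induced opening of ring C.

Step 15
Reactants: 23 (S)-5,7-bis(benzyloxy)-2-[4-{[(1R,2S)-1-[4-(benzyloxy)-3-methoxyphenyl]-1,3-dihydroxypropan-2-yl]oxy}-3,5-dimethoxyphenyl]chroman-4-one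
Product: 24 (2S)-5,7-dihydroxy-2-[4-{[(1R,2S)-1,3-dihydroxy-1-(4-hydroxy-3-methoxyphenyl)propan-2-yl]oxy}-3,5-dimethoxyphenyl]chroman-4-one
Conditions: H2 (1 atm), Pd on carbon (10 %), EtOAc–MeOH, 23 °C
Reagents that add atoms: none
Why: Neutral hydrogenolysis should remove the three O-benzyl groups while sparing the flavanone C2–O1 bond, the benzylic C7'' alcohol and the aryl ketone.

**Compound list**

1 | methyl (R)-2,2-dimethyl-1,3-dioxolane-4-carboxylate | COC(=O)[C@H]1COC(C)(C)O1 | starting material
2 | methyl (R)-2,3-dihydroxypropanoate | COC(=O)[C@@H](CO)O | intermediate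
3 | methyl (R)-2-hydroxy-3-(triisopropylsilyloxy)propanoate | COC(=O)[C@@H](CO[Si](C(C)C)(C(C)C)C(C)C)O | intermediate
4 | 4-bromo-2,6-dimethoxyphenol | COc1cc(Br)cc(OC)c1O | starting material
5 | methyl (S)-2-(4-bromo-2,6-dimethoxyphenoxy)-3-(triisopropylsilyloxy)propanoate | COC(=O)[C@H](CO[Si](C(C)C)(C(C)C)C(C)C)Oc1c(OC)cc(Br)cc1OC | intermediate
6 | 1-(benzyloxy)-4-bromo-2-methoxybenzene | COc1cc(Br)ccc1OCc1ccccc1 | starting material
7 | (S)-2-(4-bromo-2,6-dimethoxyphenoxy)-N-methoxy-N-methyl-3-(triisopropylsilyloxy)propanamide (Weinreb amide) | CON(C)C(=O)[C@H](CO[Si](C(C)C)(C(C)C)C(C)C)Oc1c(OC)cc(Br)cc1OC | intermediate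
8 | [4-(benzyloxy)-3-methoxyphenyl]magnesium bromide | COc1cc([Mg]Br)ccc1OCc1ccccc1 | intermediate
9 | (S)-1-[4-(benzyloxy)-3-methoxyphenyl]-2-(4-bromo-2,6-dimethoxyphenoxy)-3-(triisopropylsilyloxy)propan-1-one | COc1cc(C(=O)[C@H](CO[Si](C(C)C)(C(C)C)C(C)C)Oc2c(OC)cc(Br)cc2OC)ccc1OCc1ccccc1 | intermediate
10 | (1R,2S)-1-[4-(benzyloxy)-3-methoxyphenyl]-2-(4-bromo-2,6-dimethoxyphenoxy)-3-(triisopropylsilyloxy)propan-1-ol | COc1cc([C@@H](O)[C@H](CO[Si](C(C)C)(C(C)C)C(C)C)Oc2c(OC)cc(Br)cc2OC)ccc1OCc1ccccc1 | intermediate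
11 | (1R,2S)-1-[4-(benzyloxy)-3-methoxyphenyl]-2-(4-bromo-2,6-dimethoxyphenoxy)-1-(tert-butyldimethylsilyloxy)-3-(triisopropylsilyloxy)propane (Ar*–Br) | COc1cc([C@@H](O[Si](C)(C)C(C)(C)C)[C@H](CO[Si](C(C)C)(C(C)C)C(C)C)Oc2c(OC)cc(Br)cc2OC)ccc1OCc1ccccc1 | intermediate
12 | ethyl 3-oxo-3-Ar*-propanoate | COc1cc([C@@H](O[Si](C)(C)C(C)(C)C)[C@H](CO[Si](C(C)C)(C(C)C)C(C)C)Oc2c(OC)cc(C(=O)CC(=O)OCC)cc2OC)ccc1OCc1ccccc1 | intermediate
13 | ethyl (S)-3-hydroxy-3-Ar*-propanoate | COc1cc([C@@H](O[Si](C)(C)C(C)(C)C)[C@H](CO[Si](C(C)C)(C(C)C)C(C)C)Oc2c(OC)cc([C@@H](O)CC(=O)OCC)cc2OC)ccc1OCc1ccccc1 | intermediate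
14 | (S)-3-hydroxy-3-Ar*-propanoic acid | COc1cc([C@@H](O[Si](C)(C)C(C)(C)C)[C@H](CO[Si](C(C)C)(C(C)C)C(C)C)Oc2c(OC)cc([C@@H](O)CC(=O)O)cc2OC)ccc1OCc1ccccc1 | intermediate
15 | (S)-4-Ar*-oxetan-2-one | COc1cc([C@@H](O[Si](C)(C)C(C)(C)C)[C@H](CO[Si](C(C)C)(C(C)C)C(C)C)Oc2c(OC)cc([C@@H]3CC(=O)O3)cc2OC)ccc1OCc1ccccc1 | intermediate
16 | 3,5-bis(benzyloxy)phenol | Oc1cc(OCc2ccccc2)cc(OCc2ccccc2)c1 | starting material
17 | 3,5-bis(benzyloxy)-2-bromophenol | Oc1cc(OCc2ccccc2)cc(OCc2ccccc2)c1Br | intermediate
18 | [3,5-bis(benzyloxy)-2-bromophenoxy]trimethylsilane | C[Si](C)(C)Oc1cc(OCc2ccccc2)cc(OCc2ccccc2)c1Br | intermediate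
19 | lithium 3,5-bis(benzyloxy)-2-(trimethylsilyl)phenolate | [Li+].[O-]c1cc(OCc2ccccc2)cc(OCc2ccccc2)c1[Si](C)(C)C | intermediate
20 | 3,5-bis(benzyloxy)-2-(trimethylsilyl)phenyl trifluoromethanesulfonate | C[Si](C)(C)c1c(OCc2ccccc2)cc(OCc2ccccc2)cc1OS(=O)(=O)C(F)(F)F | intermediate
21 | 3,5-bis(benzyloxy)benzyne | C1#CC(OCc2ccccc2)=CC(OCc2ccccc2)=C1 | intermediate
22 | (S)-5,7-bis(benzyloxy)-2-Ar*-chroman-4-one | COc1cc([C@@H](O[Si](C)(C)C(C)(C)C)[C@H](CO[Si](C(C)C)(C(C)C)C(C)C)Oc2c(OC)cc([C@@H]3CC(=O)c4c(OCc5ccccc5)cc(OCc5ccccc5)cc4O3)cc2OC)ccc1OCc1ccccc1 | intermediate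
23 | (S)-5,7-bis(benzyloxy)-2-[4-{[(1R,2S)-1-[4-(benzyloxy)-3-methoxyphenyl]-1,3-dihydroxypropan-2-yl]oxy}-3,5-dimethoxyphenyl]chroman-4-one | COc1cc([C@@H](O)[C@H](CO)Oc2c(OC)cc([C@@H]3CC(=O)c4c(OCc5ccccc5)cc(OCc5ccccc5)cc4O3)cc2OC)ccc1OCc1ccccc1 | intermediate
24 | (2S)-5,7-dihydroxy-2-[4-{[(1R,2S)-1,3-dihydroxy-1-(4-hydroxy-3-methoxyphenyl)propan-2-yl]oxy}-3,5-dimethoxyphenyl]chroman-4-one | COc1cc([C@@H](O)[C@H](CO)Oc2c(OC)cc([C@@H]3CC(=O)c4c(O)cc(O)cc4O3)cc2OC)ccc1O | target

**Step count and risks**

Total steps: 15. Longest linear sequence: 13 steps (steps 1–10 and 13–15); steps 11 and 12 form the short arm that joins at step 13.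

Step 13 (bears the label). The lactone oxygen may be too weak a nucleophile, so that the aryne is consumed by self-condensation or by fluoride; fluoride may also open or decarboxylate the lactone, and reversible base-induced opening of ring C could erode the C2 configuration. The fallback uses known chemistry and sets out from 11. Bromine–lithium exchange (n-BuLi, THF, −78 °C), trapping with B(OiPr)3 and mild aqueous hydrolysis would give the arylboronic acid F1. Commercial 1-[2,4-bis(benzyloxy)-6-hydroxyphenyl]ethanone would be condensed with DMF dimethyl acetal to the enaminone F2 and cyclised with acid to 5,7-bis(benzyloxy)-4H-chromen-4-one F3. Palladium-catalysed asymmetric conjugate addition of F1 to F3 (Pd(OCOCF3)2, the t-BuPyOx enantiomer that delivers the (2S) product, NH4PF6, H2O, ClCH2CH2Cl, 60 °C) would then form ring C on a preformed chromone and come back to the route at 22, by-passing 12 to 15.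

Step 5. Facial selectivity may be poor if zinc does not chelate the weakly basic aryloxy oxygen and an open Felkin–Anh transition state competes, and the α-aryloxy ketone may epimerise before it is reduced. The fallback sets out from 5 and makes the C7''–aryl bond instead of the C7''–H bond under stereocontrol. Reduction with i-Bu2AlH (CH2Cl2, −78 °C) would give the aldehyde F4. Addition of [4-(benzyloxy)-3-methoxyphenyl]titanium triisopropoxide F5 (from Grignard reagent 8 and ClTi(OiPr)3, THF, −78 °C) should then follow the polar Felkin–Anh model, with the aryloxy group anti to the incoming aryl, and give the erythro alcohol, coming back to the route at 10.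

Step 10. Sulfonylation of the benzylic hydroxyl followed by decarboxylative fragmentation to the styrene may outrun the 4-exo-trig ring closure. The fallback sets out from 11. Bromine–lithium exchange and formylation (n-BuLi, then DMF, THF, −78 °C) would give the aldehyde F6. A catalytic asymmetric ketene–aldehyde [2+2] cycloaddition (acetyl chloride, i-Pr2NEt, O-trimethylsilylquinidine or its quinine pseudo-enantiomer, whichever delivers the (S)-lactone, LiClO4, CH2Cl2–Et2O, −78 °C) would then build the four-membered ring directly and come back to the route at 15, by-passing 12, 13 and 14.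

**Further compounds**

F1 | step 13 | Ar*-boronic acid | COc1cc([C@@H](O[Si](C)(C)C(C)(C)C)[C@H](CO[Si](C(C)C)(C(C)C)C(C)C)Oc2c(OC)cc(B(O)O)cc2OC)ccc1OCc1ccccc1
F2 | step 13 | (E)-1-[2,4-bis(benzyloxy)-6-hydroxyphenyl]-3-(dimethylamino)prop-2-en-1-one | CN(C)/C=C/C(=O)c1c(O)cc(OCc2ccccc2)cc1OCc1ccccc1
F3 | step 13 | 5,7-bis(benzyloxy)-4H-chromen-4-one | O=c1ccoc2cc(OCc3ccccc3)cc(OCc3ccccc3)c12
F4 | step 5 | (S)-2-(4-bromo-2,6-dimethoxyphenoxy)-3-(triisopropylsilyloxy)propanal | O=C[C@H](CO[Si](C(C)C)(C(C)C)C(C)C)Oc1c(OC)cc(Br)cc1OC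
F5 | step 5 | [4-(benzyloxy)-3-methoxyphenyl]titanium triisopropoxide | COc1cc([Ti](OC(C)C)(OC(C)C)OC(C)C)ccc1OCc1ccccc1
F6 | step 10 | Ar*-carbaldehyde | COc1cc([C@@H](O[Si](C)(C)C(C)(C)C)[C@H](CO[Si](C(C)C)(C(C)C)C(C)C)Oc2c(OC)cc(C=O)cc2OC)ccc1OCc1ccccc1
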